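Decide first to carry one number from the earlier runs to the new flasks, and leave the mechanism aside.

all flasks: free catalyst 5.1 mol%; impurity 0.42 mM

| run | starting material | remark | time |
|---|---|---|---|
| alpha | 0.029 M | run made earlier |  |
| gamma | 0.17 M | run made earlier |  |
| south-west | 0.020 M |  | 8.0 h |
| north-east | 0.040 M |  | 8.0 h |
| south | 0.080 M |  | 8.0 h |
| north-west | 0.15 M |  | 8.0 h |

| run | time / h | target / % |
|---|---|---|
| alpha | 1.00 | 15.2 |
| alpha | 2.50 | 12.2 |
| alpha | 3.00 | 11.7 |
| alpha | 5.00 | 11.6 |
| alpha | 6.00 | 12.4 |
| gamma | 0.417 | 21.8 |
| gamma | 0.833 | 17.4 |
| gamma | 1.50 | 13.5 |
| gamma | 3.00 | 10.9 |
| gamma | 6.00 | 11.6 |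

(each reading ± 1 percentage point)

- [target] at the end for south-west, north-east, south, north-west, in this order
- the course of these numbers from the first flask to the last (rises all the way / rises, then falls / hardly changes / falls all the way / falls, then rises)

- the numbers in the tables scatter by 1 percentage point (one standard deviation)
- "hardly changes" means that all values lie within two and a half points (for a concentration: within two and a half percent of the largest)

In the alpha and gamma runs, target falls from its first readings and then stays level. Average the 5 readings from 3.00 h onward, each scattered by 1 percentage point:

share = 11.6%

This is the plateau share, the fraction of the charged starting material that stands as target after the early fall, as read from these scattered readings. The gamma run was charged 5.86 times as heavily as the alpha run, yet its late readings lie on the same level within the scatter, so you take the share as independent of the charge over this range.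

Next, reckon how fast the excess dies, from the first and third gamma readings:

τ = 0.638 h

The asked 8.0 h is 12.5 such times, so on this clock, read in the gamma run, the excess shrinks to <0.001% of its size at the start. Multiplying the share by each charge gives the row:

south-west: 0.00233 M
north-east: 0.00466 M
south: 0.00931 M
north-west: 0.0175 M

The weak link is the south-west flask, which is more dilute than the alpha run with the same impurity. Assume that each impurity takes one catalyst and that the clock slows in proportion to the catalyst left. The alpha run already reads 12.2% at 2.50 h, within the scatter of the share, so stretching that time gives:

4.41 h

That is less than the asked time, so you keep the row.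

The forecast gives 0.0024 M, 0.0048 M, 0.0096 M and 0.018 M, rises all the way. It takes about 12% of the charge, a little above the share reckoned here. In its words: “This is an empirical extrapolation, not a proven mechanism.”

The flasks end at 0.00232 M, 0.00460 M, 0.00921 M and 0.0173 M, rises all the way, and the forecast stands within its margin.

    isomer of the product A ⇌ isomer of the product B (K = 0.350, k = 0.00910 min⁻¹)
    isomer of the product B ⇌ starting material (k = 0.00110 min⁻¹)
    free catalyst + impurity → spent catalyst B (k = 5300 M⁻¹ min⁻¹)
    free catalyst → spent catalyst A (k = 9.80 × 10⁻⁴ min⁻¹)
    starting material + free catalyst ⇌ target + free catalyst, rate k5*[starting material]*[free catalyst] forward; the back reaction follows from the equilibrium constant (K = 0.480, k = 7.60 M⁻¹ min⁻¹)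
    starting material ⇌ dormant form (K = 2.10, k = 0.0180 min⁻¹)
    target + free catalyst ⇌ isomer of the product A + free catalyst, rate k7*[free catalyst]*[target] forward; the back reaction follows from the equilibrium constant (K = 0.900, k = 2.60 M⁻¹ min⁻¹)

In the south-west flask, target stands at 11.9% at 4.00 h, 11.6% at 8.00 h and 11.5% at 80.0 h, while free catalyst goes from 46.5% to 0.533% of its charge between the first and the last of these times. The share can now give a second amount. Dividing it by 0.48, the equilibrium constant of starting material to target, gives 24.2% of the charge as starting material, and the north-west flask holds 24.0% at 8.00 h.

(The numbers in the tables are simulated for substances that don't exist; the scatter is artificial.)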